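The route rests on cutting the C4–C4a bond of ring C. The precursor is a (3S)-3-aryl-3-aryloxypropanoic acid whose aryloxy part, the future ring A, carries the (S)-N-methylpiperidine para to the ether oxygen (future O1) and a benzyloxy group on each side of the piperidine. Because the two ring A carbons ortho to O1 are interchanged by rotation, intramolecular Friedel–Crafts acylation at either one gives C4a with the piperidine at C6, never C8. One operation therefore closes the pyranone regiospecifically with both stereocentres already installed. Ring B carries a benzyl carbonate, which is electron-withdrawing (protecting the benzylic C2–O1 bond) and is cleaved with the benzyl ethers in one final hydrogenolysis.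

Key step: step 12

Assumption: Si-face addition to the (R)-sulfinyl imine (magnesium-chelated chair) and Re-face allyl delivery by (R)-TRIP are taken to hold for these substrates; if either sense proved opposite, the enantiomeric auxiliary or catalyst would be used and nothing else would change.

Step 1
Reactants: 1 3,5-bis(benzyloxy)phenol
Product: 3 2,6-bis(benzyloxy)-4-hydroxybenzaldehyde, via aryl iminium chloride 2 (not isolated)
Conditions: POCl3, DMF, MeCN, 0 °C to rt; then H2O, 40 °C
Reagents that add atoms: N,N-dimethylformamide (CN(C)C=O); water (O)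
Why: Vilsmeier–Haack formylation, in which the chloroiminium ion should attack mainly the ring carbon para to the free hydroxyl, as is usual for 3,5-dialkoxyphenols, while the internally hydrogen-bonded ortho-formyl isomer is less polar and is removed by chromatography.

Step 2
Reactants: 3 2,6-bis(benzyloxy)-4-hydroxybenzaldehyde
Product: 4 4-(allyloxy)-2,6-bis(benzyloxy)benzaldehyde
Conditions: allyl bromide, K2CO3, DMF, rt
Reagents that add atoms: allyl bromide (C=CCBr)
Why: Williamson ether synthesis (SN2 O-alkylation) of the acidic phenol para to the formyl group gives an allyl ether that is inert to the organometallic, acidic and reductive steps ahead and can later be removed under neutral conditions without touching the benzyl ethers.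

Step 3
Reactants: 4 4-(allyloxy)-2,6-bis(benzyloxy)benzaldehyde
Product: 5 (R)-N-{(E)-[4-(allyloxy)-2,6-bis(benzyloxy)phenyl]methylidene}-2-methylpropane-2-sulfinamide
Conditions: (R)-tert-butanesulfinamide, Ti(OEt)4, THF, 65 °C
Reagents that add atoms: (R)-2-methylpropane-2-sulfinamide (CC(C)(C)[S@@](=O)N)
Why: Ti(OEt)4-mediated condensation of a non-enolisable aldehyde with a sulfinamide (sulfinyl imine formation) should proceed because the Lewis acid both activates the hindered carbonyl and takes up the water, and no bond to the sulfur stereocentre is broken.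

Step 4
Reactants: 5 (R)-N-{(E)-[4-(allyloxy)-2,6-bis(benzyloxy)phenyl]methylidene}-2-methylpropane-2-sulfinamide; 6 1-bromo-4-chlorobutane
Product: 8 (R)-N-{(1S)-1-[4-(allyloxy)-2,6-bis(benzyloxy)phenyl]-5-chloropentyl}-2-methylpropane-2-sulfinamide, via 4-chlorobutylmagnesium bromide 7 (not isolated)
Conditions: 6, Mg, Et2O, 30 °C; then 5, CH2Cl2, −48 °C to rt; aq. NH4Cl
Reagents that add atoms: none
Why: Grignard 1,2-addition to an N-tert-butanesulfinyl aldimine in a non-coordinating solvent, where magnesium bound to the sulfinyl oxygen delivers the alkyl group through a six-membered chair to the Si face of the (R)-sulfinyl imine and so sets the (S) benzylic centre, the reagent being formed by insertion of Mg into the C–Br bond only so that the C–Cl bond remains for the ring closure.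

Step 5
Reactants: 8 (R)-N-{(1S)-1-[4-(allyloxy)-2,6-bis(benzyloxy)phenyl]-5-chloropentyl}-2-methylpropane-2-sulfinamide
Product: 10 (2S)-2-[4-(allyloxy)-2,6-bis(benzyloxy)phenyl]piperidine, via primary ammonium chloride 9 (not isolated)
Conditions: HCl (4 M in dioxane), MeOH, 0 °C; evaporate, Et2O wash; K2CO3, NaI (cat.), MeCN, 70 °C
Reagents that add atoms: none
Why: Acidolysis of the N–S bond releases the primary amine, which after neutralisation closes the piperidine by intramolecular SN2 N-alkylation (6-exo-tet, assisted by halide exchange with iodide) without involving the stereocentre.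

Step 6
Reactants: 10 (2S)-2-[4-(allyloxy)-2,6-bis(benzyloxy)phenyl]piperidine
Product: 11 (2S)-2-[4-(allyloxy)-2,6-bis(benzyloxy)phenyl]-1-methylpiperidine
Conditions: aq. CH2O, NaBH(OAc)3, 1,2-dichloroethane, rt
Reagents that add atoms: formaldehyde (C=O)
Why: Reductive amination, in which NaBH(OAc)3 reduces the iminium ion formed from the secondary amine and formaldehyde faster than the aldehyde itself, so that a single N-methyl group is introduced.

Step 7
Reactants: 11 (2S)-2-[4-(allyloxy)-2,6-bis(benzyloxy)phenyl]-1-methylpiperidine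
Product: 12 3,5-bis(benzyloxy)-4-[(2S)-1-methylpiperidin-2-yl]phenol
Conditions: Pd(PPh3)4 (cat.), morpholine, THF, rt
Reagents that add atoms: none
Why: Deallylation by allyl transfer (Tsuji–Trost type), in which zerovalent palladium ionises the aryl allyl ether to a π-allyl complex that morpholine captures, freeing the phenol under neutral conditions with the benzyl ethers and the tertiary amine untouched.

Step 8
Reactants: 13 4-hydroxybenzaldehyde
Product: 14 benzyl 4-formylphenyl carbonate
Conditions: benzyl chloroformate, Et3N, CH2Cl2, 0 °C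
Reagents that add atoms: benzyl chloroformate (O=C(Cl)OCc1ccccc1)
Why: O-Acylation of the phenol with a chloroformate under mild base gives the aryl benzyl carbonate, an electron-withdrawing protecting group that later falls off by hydrogenolysis.

Step 9
Reactants: 14 benzyl 4-formylphenyl carbonate; 15 2-allyl-4,4,5,5-tetramethyl-1,3,2-dioxaborolane
Product: 17 benzyl 4-[(1R)-1-hydroxybut-3-en-1-yl]phenyl carbonate, via pinacol borate ester 16 (not isolated)
Conditions: (R)-TRIP [(R)-3,3'-bis(2,4,6-triisopropylphenyl)-1,1'-binaphthyl-2,2'-diyl hydrogen phosphate] (5 mol%), toluene, −30 °C; aqueous work-up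
Reagents that add atoms: none
Why: Brønsted acid-catalysed allylboration through a closed chair transition state, in which the chiral phosphate holds the boronate oxygen and the formyl hydrogen so that allyl is delivered to the Re face of the aldehyde and the (R) carbinol results, under neutral conditions that the carbonate tolerates.

Step 10
Reactants: 12 3,5-bis(benzyloxy)-4-[(2S)-1-methylpiperidin-2-yl]phenol; 17 benzyl 4-[(1R)-1-hydroxybut-3-en-1-yl]phenyl carbonate
Product: 18 benzyl 4-[(1S)-1-{3,5-bis(benzyloxy)-4-[(2S)-1-methylpiperidin-2-yl]phenoxy}but-3-en-1-yl]phenyl carbonate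
Conditions: PPh3, DIAD, toluene, 0 °C to rt
Reagents that add atoms: none
Why: Mitsunobu etherification, in which the phenol (pKa near 10) displaces the oxyphosphonium group by SN2 with inversion and turns the (R) alcohol into the (S) aryl ether, while the homoallylic alcohol lacks the acidic β-hydrogens that make β-hydroxy esters eliminate and the carbonate on ring B disfavours ionisation.

Step 11
Reactants: 18 benzyl 4-[(1S)-1-{3,5-bis(benzyloxy)-4-[(2S)-1-methylpiperidin-2-yl]phenoxy}but-3-en-1-yl]phenyl carbonate
Product: 21 (3S)-3-(4-{[(benzyloxy)carbonyl]oxy}phenyl)-3-{3,5-bis(benzyloxy)-4-[(2S)-1-methylpiperidin-2-yl]phenoxy}propanoic acid, via vicinal diol 19 (not isolated), via β-aryloxy aldehyde 20 (not isolated)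
Conditions: OsO4 (cat.), NMO, citric acid, t-BuOH/H2O, rt; NaIO4, 0 °C; extract; NaClO2, NaH2PO4, 2-methyl-2-butene, t-BuOH/H2O, 0 °C
Reagents that add atoms: osmium tetroxide (O=[Os](=O)(=O)=O); N-methylmorpholine N-oxide (C[N+]1([O-])CCOCC1); sodium chlorite ([Na+].[O-]Cl=O)
Why: Osmium-catalysed dihydroxylation, periodate glycol cleavage and Pinnick oxidation, run in sequence without purification, shorten the terminal alkene by one carbon to the carboxylic acid while citric acid and the phosphate buffer keep the amine protonated, 2-methyl-2-butene traps hypochlorous acid before it can chlorinate ring A, and no stereocentre is touched.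

Step 12
Reactants: 21 (3S)-3-(4-{[(benzyloxy)carbonyl]oxy}phenyl)-3-{3,5-bis(benzyloxy)-4-[(2S)-1-methylpiperidin-2-yl]phenoxy}propanoic acid
Product: 23 benzyl 4-{(2S)-5,7-bis(benzyloxy)-6-[(2S)-1-methylpiperidin-2-yl]-4-oxo-3,4-dihydro-2H-chromen-2-yl}phenyl carbonate, via mixed trifluoroacetic anhydride 22 (not isolated)
Conditions: TFA, TFAA, CH2Cl2, 0 °C to rt; cold aq. NaHCO3
Reagents that add atoms: none
Why: TFAA converts the acid into the mixed trifluoroacetic anhydride 22, which under TFA acts as an acylium equivalent and is attacked by the ring A carbon ortho to O1 (also ortho to one benzyloxy group and para to the other), followed by loss of the ring proton; this is an intramolecular Friedel–Crafts acylation of a phloroglucinol-type ether, the established closure of 3-aryloxypropanoic acids to chroman-4-ones and flavanones. Ring C closes in a 6-exo-trig mode at the activated carbonyl, forming C4–C4a. No stereocentre is created, and C2 and the piperidine carbon are carried through because no bond to either is broken. Regioselectivity needs no control, since rotation of ring A about its O1–piperidine axis exchanges the two ortho carbons and both give the 6-substituted chromanone. What must be secured is retention at C2, which the electron-withdrawing carbonate on ring B and the short, cold reaction protect by disfavouring ionisation of the benzylic C2–O1 bond, and survival of the amine, which is held as its inert ammonium trifluoroacetate. Transfer of the alkanoyl and not the trifluoroacetyl group is inherent to such mixed anhydrides and is reinforced by the intramolecular setting.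

Step 13
Reactants: 23 benzyl 4-{(2S)-5,7-bis(benzyloxy)-6-[(2S)-1-methylpiperidin-2-yl]-4-oxo-3,4-dihydro-2H-chromen-2-yl}phenyl carbonate
Product: 24 (2S)-5,7-dihydroxy-2-(4-hydroxyphenyl)-6-[(2S)-1-methylpiperidin-2-yl]-2,3-dihydro-4H-chromen-4-one
Conditions: H2 (1 atm), 10% Pd/C, AcOH (1 equiv), EtOAc/MeOH, rt; pH 7 work-up
Reagents that add atoms: none
Why: Catalytic hydrogenolysis cleaves the two benzyl ethers and the benzyl carbonate (which then loses carbon dioxide) in one operation at room temperature, so that the base-sensitive C2 centre of the 4'-hydroxyflavanone never meets base, while the benzylic C–N and C2–O1 bonds are expected to react far more slowly.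

Compound list
1 | 3,5-bis(benzyloxy)phenol | Oc1cc(OCc2ccccc2)cc(OCc2ccccc2)c1 | starting material
2 | N-{[2,6-bis(benzyloxy)-4-hydroxyphenyl]methylidene}-N-methylmethanaminium chloride | C[N+](C)=Cc1c(OCc2ccccc2)cc(O)cc1OCc1ccccc1.[Cl-] | intermediate
3 | 2,6-bis(benzyloxy)-4-hydroxybenzaldehyde | O=Cc1c(OCc2ccccc2)cc(O)cc1OCc1ccccc1 | intermediate
4 | 4-(allyloxy)-2,6-bis(benzyloxy)benzaldehyde | C=CCOc1cc(OCc2ccccc2)c(C=O)c(OCc2ccccc2)c1 | intermediate
5 | (R)-N-{(E)-[4-(allyloxy)-2,6-bis(benzyloxy)phenyl]methylidene}-2-methylpropane-2-sulfinamide | CC(C)(C)[S@@](=O)/N=C/c1c(OCc2ccccc2)cc(OCC=C)cc1OCc1ccccc1 | intermediate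
6 | 1-bromo-4-chlorobutane | ClCCCCBr | starting material
7 | 4-chlorobutylmagnesium bromide | ClCCCC[Mg]Br | intermediate
8 | (R)-N-{(1S)-1-[4-(allyloxy)-2,6-bis(benzyloxy)phenyl]-5-chloropentyl}-2-methylpropane-2-sulfinamide | CC(C)(C)[S@@](=O)N[C@@H](CCCCCl)c1c(OCc2ccccc2)cc(OCC=C)cc1OCc1ccccc1 | intermediate
9 | (1S)-1-[4-(allyloxy)-2,6-bis(benzyloxy)phenyl]-5-chloropentan-1-aminium chloride | [NH3+][C@@H](CCCCCl)c1c(OCc2ccccc2)cc(OCC=C)cc1OCc1ccccc1.[Cl-] | intermediate
10 | (2S)-2-[4-(allyloxy)-2,6-bis(benzyloxy)phenyl]piperidine | N1CCCC[C@H]1c1c(OCc2ccccc2)cc(OCC=C)cc1OCc1ccccc1 | intermediate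
11 | (2S)-2-[4-(allyloxy)-2,6-bis(benzyloxy)phenyl]-1-methylpiperidine | CN1CCCC[C@H]1c1c(OCc2ccccc2)cc(OCC=C)cc1OCc1ccccc1 | intermediate
12 | 3,5-bis(benzyloxy)-4-[(2S)-1-methylpiperidin-2-yl]phenol | CN1CCCC[C@H]1c1c(OCc2ccccc2)cc(O)cc1OCc1ccccc1 | intermediate
13 | 4-hydroxybenzaldehyde | O=Cc1ccc(O)cc1 | starting material
14 | benzyl 4-formylphenyl carbonate | O=Cc1ccc(OC(=O)OCc2ccccc2)cc1 | intermediate
15 | 2-allyl-4,4,5,5-tetramethyl-1,3,2-dioxaborolane (allylboronic acid pinacol ester) | C=CCB1OC(C)(C)C(C)(C)O1 | starting material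
16 | benzyl 4-{(1R)-1-[(4,4,5,5-tetramethyl-1,3,2-dioxaborolan-2-yl)oxy]but-3-en-1-yl}phenyl carbonate | C=CC[C@@H](OB1OC(C)(C)C(C)(C)O1)c1ccc(OC(=O)OCc2ccccc2)cc1 | intermediate
17 | benzyl 4-[(1R)-1-hydroxybut-3-en-1-yl]phenyl carbonate | C=CC[C@@H](O)c1ccc(OC(=O)OCc2ccccc2)cc1 | intermediate
18 | benzyl 4-[(1S)-1-{3,5-bis(benzyloxy)-4-[(2S)-1-methylpiperidin-2-yl]phenoxy}but-3-en-1-yl]phenyl carbonate | CN1CCCC[C@H]1c1c(OCc2ccccc2)cc(O[C@@H](CC=C)c2ccc(OC(=O)OCc3ccccc3)cc2)cc1OCc1ccccc1 | intermediate
19 | benzyl 4-[(1S)-1-{3,5-bis(benzyloxy)-4-[(2S)-1-methylpiperidin-2-yl]phenoxy}-3,4-dihydroxybutyl]phenyl carbonate (both configurations at the new carbinol carbon) | CN1CCCC[C@H]1c1c(OCc2ccccc2)cc(O[C@@H](CC(O)CO)c2ccc(OC(=O)OCc3ccccc3)cc2)cc1OCc1ccccc1 | intermediate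
20 | benzyl 4-[(1S)-1-{3,5-bis(benzyloxy)-4-[(2S)-1-methylpiperidin-2-yl]phenoxy}-3-oxopropyl]phenyl carbonate | CN1CCCC[C@H]1c1c(OCc2ccccc2)cc(O[C@@H](CC=O)c2ccc(OC(=O)OCc3ccccc3)cc2)cc1OCc1ccccc1 | intermediate
21 | (3S)-3-(4-{[(benzyloxy)carbonyl]oxy}phenyl)-3-{3,5-bis(benzyloxy)-4-[(2S)-1-methylpiperidin-2-yl]phenoxy}propanoic acid | CN1CCCC[C@H]1c1c(OCc2ccccc2)cc(O[C@@H](CC(=O)O)c2ccc(OC(=O)OCc3ccccc3)cc2)cc1OCc1ccccc1 | intermediate
22 | mixed anhydride of acid 21 and trifluoroacetic acid, as the trifluoroacetic acid salt of the amine | CN1CCCC[C@H]1c1c(OCc2ccccc2)cc(O[C@@H](CC(=O)OC(=O)C(F)(F)F)c2ccc(OC(=O)OCc3ccccc3)cc2)cc1OCc1ccccc1.OC(=O)C(F)(F)F | intermediate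
23 | benzyl 4-{(2S)-5,7-bis(benzyloxy)-6-[(2S)-1-methylpiperidin-2-yl]-4-oxo-3,4-dihydro-2H-chromen-2-yl}phenyl carbonate | CN1CCCC[C@H]1c1c(OCc2ccccc2)cc2c(c1OCc1ccccc1)C(=O)C[C@@H](c1ccc(OC(=O)OCc3ccccc3)cc1)O2 | intermediate
24 | (2S)-5,7-dihydroxy-2-(4-hydroxyphenyl)-6-[(2S)-1-methylpiperidin-2-yl]-2,3-dihydro-4H-chromen-4-one | CN1CCCC[C@H]1c1c(O)cc2c(c1O)C(=O)C[C@@H](c1ccc(O)cc1)O2 | target

Total step count: 13. Longest linear sequence: 11 steps (steps 1 to 7, then 10 to 13, from compound 1).

Steps most likely to fail

Step 12 (key step). What may go wrong: acid-promoted ionisation of the benzylic C2–O1 bond before or after acylation (loss of configuration at C2 or cleavage of the ether), acid-induced loss of benzyl groups, or trifluoroacetylation of ring A in competition with ring closure. Fallback: the same C4–C4a bond is made by an anionic instead of a cationic closure (Parham cyclisation). It sets out from acid 21, which is coupled with N,O-dimethylhydroxylamine hydrochloride (EDC, i-Pr2NEt, CH2Cl2) to give the N-methoxy-N-methylamide F1. One equivalent of NBS in MeCN at −20 °C, applied to the trifluoroacetate salt of the amine, should brominate ring A once at a carbon ortho to the ether oxygen and give the aryl bromide F2; the two ortho carbons are equivalent, so only one monobromide exists. Bromine–lithium exchange with t-BuLi in THF at −100 °C then lets the aryllithium add to the amide carbonyl, and work-up releases chromanone 23, where the route is rejoined.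

Step 4. What may go wrong: poor or reversed facial selectivity, because an ortho benzyloxy oxygen can compete with the sulfinyl oxygen for magnesium and open the chair transition state, together with slow addition to the electron-rich, doubly ortho-substituted imine. Fallback: auxiliary control is given up for a racemic synthesis and separation of enantiomers. It sets out from aldehyde 4, which with LiHMDS in THF gives the N-trimethylsilyl imine F3. Addition of Grignard reagent 7 and aqueous work-up give the racemic 1-aryl-5-chloropentan-1-amine F4, which is cyclised with K2CO3 and NaI in MeCN to the racemic piperidine F5. Preparative chromatography on a chiral stationary phase separates the enantiomers; the (S)-enantiomer is compound 10, where the route is rejoined.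

Step 11. What may go wrong: oxidation at the wrong site (N-oxidation or N-demethylation of the piperidine, chlorination of the electron-rich ring A by hypochlorite) or β-elimination of the aryloxy group from the intermediate aldehyde. Fallback: the carboxyl carbon is brought in at the acid oxidation level, so that no oxidation follows the coupling. It sets out from aldehyde 14 and uses phenol 12. Addition of the lithium enolate of tert-butyl acetate (LDA, THF, −78 °C) to 14 gives the racemic β-hydroxy ester F6, Dess–Martin periodinane gives the β-keto ester F7, and asymmetric transfer hydrogenation with RuCl[(R,R)-TsDPEN](p-cymene) in HCO2H/Et3N should give the (R)-β-hydroxy ester F8. Mitsunobu coupling of F8 with 12 (PPh3, DIAD, toluene, −20 °C, inversion; run cold to hold back elimination to the cinnamate) gives the (S)-tert-butyl ester F9, and TFA in CH2Cl2 cleaves it to acid 21, where the route is rejoined.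

Further compounds
F1 | step 12 | (3S)-3-(4-{[(benzyloxy)carbonyl]oxy}phenyl)-3-{3,5-bis(benzyloxy)-4-[(2S)-1-methylpiperidin-2-yl]phenoxy}-N-methoxy-N-methylpropanamide | CN1CCCC[C@H]1c1c(OCc2ccccc2)cc(O[C@@H](CC(=O)N(C)OC)c2ccc(OC(=O)OCc3ccccc3)cc2)cc1OCc1ccccc1
F2 | step 12 | (3S)-3-(4-{[(benzyloxy)carbonyl]oxy}phenyl)-3-{3,5-bis(benzyloxy)-2-bromo-4-[(2S)-1-methylpiperidin-2-yl]phenoxy}-N-methoxy-N-methylpropanamide | CN1CCCC[C@H]1c1c(OCc2ccccc2)cc(O[C@@H](CC(=O)N(C)OC)c2ccc(OC(=O)OCc3ccccc3)cc2)c(Br)c1OCc1ccccc1
F3 | step 4 | (E)-1-[4-(allyloxy)-2,6-bis(benzyloxy)phenyl]-N-(trimethylsilyl)methanimine | C[Si](C)(C)/N=C/c1c(OCc2ccccc2)cc(OCC=C)cc1OCc1ccccc1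
F4 | step 4 | racemic 1-[4-(allyloxy)-2,6-bis(benzyloxy)phenyl]-5-chloropentan-1-amine | NC(CCCCCl)c1c(OCc2ccccc2)cc(OCC=C)cc1OCc1ccccc1
F5 | step 4 | racemic 2-[4-(allyloxy)-2,6-bis(benzyloxy)phenyl]piperidine | C=CCOc1cc(OCc2ccccc2)c(C2CCCCN2)c(OCc2ccccc2)c1
F6 | step 11 | racemic tert-butyl 3-(4-{[(benzyloxy)carbonyl]oxy}phenyl)-3-hydroxypropanoate | CC(C)(C)OC(=O)CC(O)c1ccc(OC(=O)OCc2ccccc2)cc1
F7 | step 11 | tert-butyl 3-(4-{[(benzyloxy)carbonyl]oxy}phenyl)-3-oxopropanoate | CC(C)(C)OC(=O)CC(=O)c1ccc(OC(=O)OCc2ccccc2)cc1
F8 | step 11 | tert-butyl (3R)-3-(4-{[(benzyloxy)carbonyl]oxy}phenyl)-3-hydroxypropanoate | CC(C)(C)OC(=O)C[C@@H](O)c1ccc(OC(=O)OCc2ccccc2)cc1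
F9 | step 11 | tert-butyl (3S)-3-(4-{[(benzyloxy)carbonyl]oxy}phenyl)-3-{3,5-bis(benzyloxy)-4-[(2S)-1-methylpiperidin-2-yl]phenoxy}propanoate | CN1CCCC[C@H]1c1c(OCc2ccccc2)cc(O[C@@H](CC(=O)OC(C)(C)C)c2ccc(OC(=O)OCc3ccccc3)cc2)cc1OCc1ccccc1
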